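**Slow balance.** Look first for what lags. Of the two charges that get used up, the starting material is the smaller (the limiting reagent), so whatever of it is not yet product is still starting material or intermediate.

| flask | starting material | reagent | catalyst | remark | time |
|---|---|---|---|---|---|
| epsilon | 1.5 M | 3 M | 150 mM | run made earlier |  |
| alpha | 1.5 M | 3 M | 330 mM | run made earlier |  |
| beta | 0.75 M | 3 M | 220 mM | run made earlier |  |
| flask | 1.5 M | 3.00 M | 220 mM |  | 10 d |

| run | time / d | product / % | crystals / % | starting material / % |
|---|---|---|---|---|
| epsilon | 1.04 | 6.5 | 1.1 | 61.6 |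
| epsilon | 3.00 | 29.5 | 24.6 | 24.0 |
| epsilon | 5.00 | 51.7 | 46.7 | 9.2 |
| epsilon | 8.00 | 71.9 | 67.4 | 2.2 |
| alpha | 2.08 | 47.3 | 42.2 | 11.9 |
| alpha | 4.00 | 75.5 | 71.0 | 1.7 |
| alpha | 6.00 | 89.0 | 84.4 | 0.2 |
| alpha | 8.00 | 94.1 | 90.6 | 0 |
| beta | 0.625 | 4.8 | 0 | 64.4 |
| beta | 1.67 | 23.0 | 14.7 | 32.1 |
| beta | 3.00 | 47.7 | 38.8 | 13.0 |
| beta | 8.00 | 89.6 | 82.1 | 0.2 |

(each reading ± 0.3 percentage points)

1. the product and crystals together standing at 10 d, as a percentage of the starting material charged
2. concentration of product in solution at 10 d, in percent of saturation

**Alpha days.** Both steps carry the catalyst, and epsilon and alpha share the flask's other charges. The flask's 10 d therefore come to 6.67 d in alpha days, the time multiplied by the catalyst charged and divided by alpha's catalyst. Test it: epsilon at 8.00 d counts 3.64 d and stands at 71.9%, a little below alpha's 75.5% at 4.00 d.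

**Time ladder.** Put crystals on the quick rung: epsilon's product climbs from 29.5% at 3.00 d to 71.9% at 8.00 d, while the part outside crystals goes from 4.9 percentage points to 4.5 points. Next comes starting material: epsilon's readings give a half-life of 0.983 d at the flask's catalyst, leaving 0.0866% at the end. Intermediate comes last: by the balance, alpha holds 10.8% at 6.00 d and 5.90% at 8.00 d, which reads as a half-life of 3.44 d in flask time. So expect intermediate, not starting material, to make up the shortfall in the flask. A straight line between alpha's 89.0% and 94.1%, read at 6.67 d of alpha's time, gives 90.7%.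

**The forecast.** It gives 91.2% (90.2% to 92.2%), above my line, and 110% of saturation (100% to 125%), holding that “Time × catalyst therefore scales the kinetics”.

**The result.** The flask gives 91.3% and 102% of saturation, so the forecast's saturation stands 7.5 points too high.

    starting material + catalyst → catalyst + intermediate (k = 0.00220 /M/min)
    reagent + catalyst + intermediate → catalyst + product (k = 4.80 × 10⁻⁴ /M²/min)
    crystals ⇌ product, rate k3*(cs3 - [product]) while solid is left; crystals form when [product] > cs3 (solubility = 0.0610 M, k = 0.0150 /min)

**Not at rest.** The flask's 91.3% lies between alpha's 89.0% and 94.1%, the readings on either side of 6.67 d, and at 10 d the flask is still moving: intermediate stands at 8.62% and crystals at 87.1%. The neighbour with 0.55 M of catalyst counts 16.7 d of alpha's time at 10 d and stands at 99.7%, with intermediate at 0.264%. Ten times the time, 66.7 d of alpha's time for the flask, brings product and crystals together to 100%, intermediate to 0%, crystals to 95.9%, and reagent from 54.4% to 50.0% of its charge.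

(The earlier runs and the new flask were computed with constants of no real substance; the scatter is artificial.)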